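Assumption: the configuration read from the SMILES is (5R,6R,1′S) in the numbering defined below, and (S)-BINAP is taken to deliver the aryl group to the α-si face of an (E)-acyclic enone, as the accepted quadrant model predicts; if the sense were the opposite, (R)-BINAP would be used in step 11.

## Structural features

- The core is a 5,6-dihydro-1H-phenalen-1-one (atoms C1–C9b), a tautomer of a 1,3,6,8-tetraoxygenated naphthalene. Ring D is a vinylogous acid and para-quinone methide (C1=O, C2–H, C3–OH, C3a=C4). Ring B is benzenoid (C6a, C7–O–aryl, C8–H, C9–OH, C9a, C9b). Ring C (C3a, C4, C5, C6, C6a, C9b) carries a 2,6-dihydroxyphenyl group (ring E) on the sp2 carbon C4.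
- A bridge C1′H(CH3)–C2′H2–C3′(=O) runs from C5 to C2″ of a 3″-hydroxyphenyl ring (ring A), whose C1″ is bonded through an ether oxygen to C7. This closes a ten-membered ring (ring F: C5, C1′, C2′, C3′, C2″, C1″, O, C7, C6a, C6) that holds both an aryl ketone and a diaryl ether.
- Three contiguous stereocenters lie on ring F: C6 (R, methyl), C5 (R) and C1′ (S, methyl). The C6 methyl and the C5–C1′ bond are trans on ring C.
- Fragile points are the air-sensitive polyphenol, the quinone methide, the γ-acidic C5–H (epimerisable through the dienol with a C4=C5 bond), and the hydrogen shifts of 1H-phenalenes, which would erase C6.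
- The real difficulty is ring F together with the C6/C5/C1′ triad: a medium ring closed next to a fully substituted ring C.
- The key step exploits two facts. C5 is the γ-terminus of the ring D vinylogous acid (dienol O3–C3=C3a–C4=C5) and C1′ is β to the ring A ketone C3′, so the C5–C1′ bond of ring F is a vinylogous Michael bond. C3a–C4 of ring C is a peri Friedel–Crafts bond, ortho to O3 and para to O1.
- Both C4 units (C4/C5/C6 and C3′/C2′/C1′) are the same 1-(2,6-dioxyphenyl)but-2-en-1-one motif, which keeps the building blocks simple.

## Logic of the disconnections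

**21 ⇒ 18 (key).** Bonds cut: C5–C1′ (ring F) and C3a–C4 (ring C, the C3a=C4 double bond returning to a C4 ketone). The enone C1′=C2′ that results is stored as an O–C1′ bond to the ring A oxygen. In one sentence: 18 is converted into 21 by peri cyclodehydration followed by a ring-F-closing vinylogous Michael addition. Reason: C5–C1′ is the one bond of ring F whose two ends have matched natural polarity, and cutting it removes ring F and two of the three stereocenters at once; C3a–C4 is the bond that the most nucleophilic ring carbon forms readily. Gain: a bridged pentacycle with three stereocenters becomes an open-chain aryl ketone with one controlling stereocenter (C6). Demand: C6 alone must direct C5 and C1′, the enone must be released under the conditions of the C–C bond formation, ring closure must beat intermolecular addition, and C6 must not be scrambled through a 1H-phenalene (19 and 20 are the intermediates).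

**18 ⇒ 17.** Bonds cut: five O–benzyl bonds. Reason: O1 and O3 must be free to act as the electron source in the key step, and freeing the other phenols at the same time avoids any deprotection of 21. Gain: one hydrogenolysis removes every protecting group. Demand: both ketones and the diaryl ether must survive, and the product is air-sensitive.

**17 ⇒ 11 + 16.** Bond cut: C6–C6a. Reason: this aryl–C(sp3) bond is β to the C4 ketone, so it is a conjugate-arylation bond, and it creates the only stereocenter that is taken from a catalyst. Gain: the skeleton falls into two halves of similar size. Demand: the hindered aryl boron group of 11 must add faster than it is lost by protonolysis, and the masked enone of 11 must stay closed.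

**16 ⇒ 15 ⇒ 12 + 13 (via 14).** Bond cut: ring E–C4 (aryl–carbonyl). Reason: the position between the two oxygens of 12 is the natural site of lithiation. Gain: two commercial compounds. Demand: 1,2-addition to 13 and retention of the E geometry through the oxidation.

**11 ⇒ 10 ⇒ 9 ⇒ 8.** Bonds cut: C6a–B, O9–benzyl, C6a–Br. Reason: C6a is para to the free O9 hydroxyl of 8 and ortho to the aryloxy group, so halogenation there is innate. Gain: no directing group is needed. Demand: para rather than ortho attack, and a borylation that tolerates the ketone.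

**8 ⇒ 4 + 7.** Bond cut: O–C1″ (diaryl ether). Reason: made intermolecularly and early, the ether costs no ring strain, and the fluorine of 7 is activated by its ortho carbonyl. Gain: ring A arrives complete with its masked enone. Demand: arylation at O7 only (the less hindered of the two hydroxyls of 4).

**7 ⇒ 5 + 6.** Bonds cut: O–C1′ and C1′–C2′. Reason: amine-mediated aldol condensation and ring closure. Gain: two commercial compounds. Demand: none on stereochemistry, since this centre becomes sp2 in the key step.

**4 ⇒ 3 ⇒ 2 ⇒ 1.** Bonds cut: C7–C8 (Claisen condensation that builds ring B), C9–C9a (Friedel–Crafts acetylation) and two O–benzyl bonds. Reason: building ring B onto a symmetrical benzene differentiates the two rings of the naphthalene from the start (ring D oxygens protected, ring B oxygens free). Gain: a commercial phenylacetate. Demand: acetylation ortho to the acetate arm.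

## Other disconnections considered

Alternative 1: Cut the diaryl ether O–C1″ last (the first idea that comes to mind). The forward key step would be an intramolecular SNAr or Ullmann etherification of the C7 hydroxyl of fluoro ketone A1. The chosen plan is preferred because a ten-membered ring would have to be closed by C–O bond formation between two ortho-substituted arenes, with O3 and O9 of A1 competing as nucleophiles. All three stereocenters of A1 would have to be built in separate operations before the ring exists, which adds steps and protecting groups. In the chosen plan the ether is made without strain at the start.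

Alternative 2: Cut the aryl ketone bond C3′–C2″. The forward key step would be an intramolecular Friedel–Crafts (or Fries-type) acylation of ring A of seco acid A2. The acyl group would have to enter between the two oxygen substituents of ring A, the least favoured site of a resorcinol monoether, so the para position would be expected to react and give a twelve-membered isomer. An anionic variant is ruled out by the acidic vinylogous acid of A2. The stereotriad would again be made beforehand, step by step.

Alternative 3: Cut C6–C6a and C3a–C4 together. The forward key step would be a double Friedel–Crafts peri-annulation of the naphthalene of α-ethylidene 1,5-diketone A3 onto its own enone, closing rings C and F in one event. The first bond would be a ten-membered closure through the less nucleophilic peri carbon C6a, while the more nucleophilic C3a competes for the enone β-carbon and would reverse the regiochemistry. C6 and C5 would have to be controlled from the remote C1′ centre of a flexible chain. A3 itself needs an enantioselective coupling of two β-substituted aryl enones, a poor substrate class. The chosen plan sets C6 by a reliable catalytic arylation and relays it through the rigid phenalene.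

Key step: step 13

## Route

Step 1
Reactants: 1 methyl 2-(3,5-dihydroxyphenyl)acetate
Product: 2 methyl 2-[3,5-bis(benzyloxy)phenyl]acetate
Conditions: BnBr, K2CO3, acetone, reflux
Reagents that add atoms: benzyl bromide, BrCc1ccccc1
Why: Williamson etherification of both phenols; carbonate is too weak to deprotonate the arylacetate α-carbon, so only O-alkylation is expected.

Step 2
Reactants: 2 methyl 2-[3,5-bis(benzyloxy)phenyl]acetate
Product: 3 methyl 2-[2-acetyl-3,5-bis(benzyloxy)phenyl]acetate
Conditions: Ac2O, Sc(OTf)3 (10 mol %), LiClO4, MeNO2, 50 °C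
Reagents that add atoms: acetic anhydride, CC(=O)OC(C)=O
Why: Friedel–Crafts acylation; the position next to the acetate arm is ortho to one benzyloxy group and para to the other and is less hindered than the site between the two ethers.

Step 3
Reactants: 3 methyl 2-[2-acetyl-3,5-bis(benzyloxy)phenyl]acetate
Product: 4 6,8-bis(benzyloxy)naphthalene-1,3-diol
Conditions: NaOMe, MeOH, reflux, argon; aq. HCl
Reagents that add atoms: none
Why: Intramolecular Claisen (Dieckmann-type) condensation of the methyl ketone enolate onto the ester; the 1,3-diketone aromatises to the naphthalenediol, which drives the reaction to completion.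

Step 4
Reactants: 5 1-(2-fluoro-6-hydroxyphenyl)ethan-1-one; 6 acetaldehyde
Product: 7 rac-5-fluoro-2-methylchroman-4-one
Conditions: pyrrolidine (0.5 equiv), MeOH, 40 °C, sealed vessel
Reagents that add atoms: none
Why: Kabbe condensation (enamine aldol, dehydration, oxa-Michael ring closure); the ionised phenol protects the C–F bond from substitution by the amine. The new centre is racemic, which is immaterial because it becomes sp2 in step 13.

Step 5
Reactants: 4 6,8-bis(benzyloxy)naphthalene-1,3-diol; 7 rac-5-fluoro-2-methylchroman-4-one
Product: 8 5-{[5,7-bis(benzyloxy)-4-hydroxynaphthalen-2-yl]oxy}-2-methylchroman-4-one (racemic)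
Conditions: Cs2CO3 (1.1 equiv), DMSO, 70 °C, argon
Reagents that add atoms: none
Why: SNAr; the fluorine is activated by the ortho carbonyl. The 3-hydroxyl of 4 is the less hindered and more acidic one (the 1-hydroxyl is held in a peri hydrogen bond to the 8-benzyloxy oxygen), so mono-arylation there is expected.

Step 6
Reactants: 8 5-{[5,7-bis(benzyloxy)-4-hydroxynaphthalen-2-yl]oxy}-2-methylchroman-4-one
Product: 9 5-{[5,7-bis(benzyloxy)-1-bromo-4-hydroxynaphthalen-2-yl]oxy}-2-methylchroman-4-one
Conditions: NBS (1.0 equiv), MeCN, −30 °C
Reagents that add atoms: N-bromosuccinimide, O=C1CCC(=O)N1Br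
Why: Electrophilic aromatic bromination; the α-carbon para to the free hydroxyl and ortho to the aryloxy group gives a Wheland ion stabilised by both oxygens without disturbing the second benzenoid ring, so it should react before the ortho carbon or the dibenzyloxy ring.

Step 7
Reactants: 9 5-{[5,7-bis(benzyloxy)-1-bromo-4-hydroxynaphthalen-2-yl]oxy}-2-methylchroman-4-one
Product: 10 2-methyl-5-{[4,5,7-tris(benzyloxy)-1-bromonaphthalen-2-yl]oxy}chroman-4-one
Conditions: BnBr, K2CO3, DMF, rt
Reagents that add atoms: benzyl bromide, BrCc1ccccc1
Why: Williamson etherification; it masks the naphthol for the two metal-catalysed steps and joins the other benzyl ethers for a single hydrogenolysis.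

Step 8
Reactants: 10 2-methyl-5-{[4,5,7-tris(benzyloxy)-1-bromonaphthalen-2-yl]oxy}chroman-4-one
Product: 11 2-methyl-5-{[4,5,7-tris(benzyloxy)-1-(4,4,5,5-tetramethyl-1,3,2-dioxaborolan-2-yl)naphthalen-2-yl]oxy}chroman-4-one
Conditions: B2pin2, Pd2(dba)3 (2.5 mol %), SPhos, KOAc, dioxane, 90 °C
Reagents that add atoms: bis(pinacolato)diboron, CC1(C)OB(OC1(C)C)B1OC(C)(C)C(C)(C)O1
Why: Miyaura borylation; it tolerates the ketone (unlike halogen–lithium exchange), and a bulky biaryl phosphine is chosen for the hindered, electron-rich bromide.

Step 9
Reactants: 12 1,3-bis(benzyloxy)benzene; 13 (E)-but-2-enal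
Product: 15 (E)-1-[2,6-bis(benzyloxy)phenyl]but-2-en-1-ol (racemic), via aryllithium 14 (not isolated)
Conditions: n-BuLi, THF, 0 °C; then 13, −78 °C; H2O
Reagents that add atoms: none
Why: Directed ortho-lithiation at the carbon flanked by the two ether oxygens, then 1,2-addition of the aryllithium to the enal; the carbinol centre is removed in step 10.

Step 10
Reactants: 15 (E)-1-[2,6-bis(benzyloxy)phenyl]but-2-en-1-ol
Product: 16 (E)-1-[2,6-bis(benzyloxy)phenyl]but-2-en-1-one
Conditions: MnO2, CH2Cl2, rt
Reagents that add atoms: none
Why: MnO2 oxidation of an alcohol that is both allylic and benzylic; the E geometry of the alkene is retained.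

Step 11
Reactants: 11 2-methyl-5-{[4,5,7-tris(benzyloxy)-1-(4,4,5,5-tetramethyl-1,3,2-dioxaborolan-2-yl)naphthalen-2-yl]oxy}chroman-4-one; 16 (E)-1-[2,6-bis(benzyloxy)phenyl]but-2-en-1-one
Product: 17 (3R)-1-[2,6-bis(benzyloxy)phenyl]-3-{4,5,7-tris(benzyloxy)-2-[(2-methyl-4-oxochroman-5-yl)oxy]naphthalen-1-yl}butan-1-one (both epimers at the chromanone carbon)
Conditions: [Rh(cod)Cl]2 (3 mol %), (S)-BINAP (7 mol %), aq. KOH (0.3 equiv), dioxane/H2O 10:1, 50 °C
Reagents that add atoms: none
Why: Hayashi–Miyaura asymmetric 1,4-addition; the BINAP-bound aryl–rhodium species inserts the E-enone through its α-si face and sets the (3R) centre (C6 of the target), and the resulting rhodium enolate is protonated by water. The chromanone and its racemic centre are spectators, so two epimers that converge in step 13 are expected.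

Step 12
Reactants: 17 (3R)-1-[2,6-bis(benzyloxy)phenyl]-3-{4,5,7-tris(benzyloxy)-2-[(2-methyl-4-oxochroman-5-yl)oxy]naphthalen-1-yl}butan-1-one
Product: 18 (3R)-1-(2,6-dihydroxyphenyl)-3-{4,5,7-trihydroxy-2-[(2-methyl-4-oxochroman-5-yl)oxy]naphthalen-1-yl}butan-1-one
Conditions: H2 (1 atm), Pd/C, EtOAc/MeOH, rt; filtered under argon and used at once
Reagents that add atoms: none
Why: Hydrogenolysis of five benzyl aryl ethers; the hydrogen-bonded aryl ketones, the chromanone and the diaryl ether are not expected to be reduced under these mild conditions.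

Step 13
Reactants: 18 (3R)-1-(2,6-dihydroxyphenyl)-3-{4,5,7-trihydroxy-2-[(2-methyl-4-oxochroman-5-yl)oxy]naphthalen-1-yl}butan-1-one
Product: 21 the target (5R,6R,1′S), via quinone methide 19 (not isolated), via ring-opened enone 20 (not isolated)
Conditions: stage 1: TsOH·H2O (0.2 equiv), degassed MeCN, 50 °C; stage 2: diluted with degassed MeOH to 1 mM, DBU (5 equiv), 45 °C; aq. HCl
Reagents that add atoms: none
Why: Stage 1 is a Friedel–Crafts cyclodehydration (closest known type: Bradsher-type peri closure of 3-(1-naphthyl)propyl ketones): C3a, the ring carbon ortho to O3 and para to O1, attacks the protonated C4 ketone in the 6-exo-trig mode and water leaves through the para oxygen, which gives quinone methide 19 and closes ring C. Stage 2 is an E1cB opening of the chromanone (retro-oxa-Michael) to (E)-enone 20 followed by a vinylogous Michael addition: the extended dienolate of the ring D vinylogous acid attacks through its γ-carbon C5 at the enone β-carbon C1′ and closes ring F in the 10-endo-trig mode. C5 is controlled by C6: the C6 methyl sits pseudoaxial to avoid the C7 aryloxy group, the tether hanging from the C7 oxygen swings over the other face, and the new bond forms anti to the methyl (trans C5/C6). C1′ is controlled by the ring being formed: C2′ must point back toward C6a, which leaves one slot over the ring C π-face and one outside it, so hydrogen goes inside and methyl outside, and on an E-enone this is the S centre. The step needs site selectivity for C5: C2 cannot reach C1′, and C8 is not activated because O9–H stays un-ionised in its peri hydrogen bond to O1 and attack there would cost ring B its aromaticity. It also needs C–C bond formation to beat reclosure to the chromanone, which is secured because the oxa-Michael reaction is reversible whereas the carbon adduct is a stabilised vinylogous carboxylate. C6 is kept because the system rests as the quinone methide and not as a 1H-phenalene.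

## Compound list

1 | methyl 2-(3,5-dihydroxyphenyl)acetate | COC(=O)Cc1cc(O)cc(O)c1 | starting material
2 | methyl 2-[3,5-bis(benzyloxy)phenyl]acetate | COC(=O)Cc1cc(OCc2ccccc2)cc(OCc2ccccc2)c1 | intermediate
3 | methyl 2-[2-acetyl-3,5-bis(benzyloxy)phenyl]acetate | COC(=O)Cc1cc(OCc2ccccc2)cc(OCc2ccccc2)c1C(C)=O | intermediate
4 | 6,8-bis(benzyloxy)naphthalene-1,3-diol | Oc1cc(O)cc2cc(OCc3ccccc3)cc(OCc3ccccc3)c12 | intermediate
5 | 1-(2-fluoro-6-hydroxyphenyl)ethan-1-one | CC(=O)c1c(O)cccc1F | starting material
6 | acetaldehyde | CC=O | starting material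
7 | rac-5-fluoro-2-methylchroman-4-one | CC1CC(=O)c2c(F)cccc2O1 | intermediate
8 | 5-{[5,7-bis(benzyloxy)-4-hydroxynaphthalen-2-yl]oxy}-2-methylchroman-4-one (racemic) | CC1CC(=O)c2c(Oc3cc(O)c4c(OCc5ccccc5)cc(OCc5ccccc5)cc4c3)cccc2O1 | intermediate
9 | 5-{[5,7-bis(benzyloxy)-1-bromo-4-hydroxynaphthalen-2-yl]oxy}-2-methylchroman-4-one (racemic) | CC1CC(=O)c2c(Oc3cc(O)c4c(OCc5ccccc5)cc(OCc5ccccc5)cc4c3Br)cccc2O1 | intermediate
10 | 2-methyl-5-{[4,5,7-tris(benzyloxy)-1-bromonaphthalen-2-yl]oxy}chroman-4-one (racemic) | CC1CC(=O)c2c(Oc3cc(OCc5ccccc5)c4c(OCc5ccccc5)cc(OCc5ccccc5)cc4c3Br)cccc2O1 | intermediate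
11 | 2-methyl-5-{[4,5,7-tris(benzyloxy)-1-(4,4,5,5-tetramethyl-1,3,2-dioxaborolan-2-yl)naphthalen-2-yl]oxy}chroman-4-one (racemic) | CC1CC(=O)c2c(Oc3cc(OCc5ccccc5)c4c(OCc5ccccc5)cc(OCc5ccccc5)cc4c3B3OC(C)(C)C(C)(C)O3)cccc2O1 | intermediate
12 | 1,3-bis(benzyloxy)benzene | c1ccc(COc2cccc(OCc3ccccc3)c2)cc1 | starting material
13 | (E)-but-2-enal | C/C=C/C=O | starting material
14 | [2,6-bis(benzyloxy)phenyl]lithium | [Li]c1c(OCc2ccccc2)cccc1OCc1ccccc1 | intermediate
15 | (E)-1-[2,6-bis(benzyloxy)phenyl]but-2-en-1-ol (racemic) | C/C=C/C(O)c1c(OCc2ccccc2)cccc1OCc1ccccc1 | intermediate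
16 | (E)-1-[2,6-bis(benzyloxy)phenyl]but-2-en-1-one | C/C=C/C(=O)c1c(OCc2ccccc2)cccc1OCc1ccccc1 | intermediate
17 | (3R)-1-[2,6-bis(benzyloxy)phenyl]-3-{4,5,7-tris(benzyloxy)-2-[(2-methyl-4-oxochroman-5-yl)oxy]naphthalen-1-yl}butan-1-one (both epimers at the chromanone carbon) | CC1CC(=O)c2c(Oc3cc(OCc5ccccc5)c4c(OCc5ccccc5)cc(OCc5ccccc5)cc4c3[C@H](C)CC(=O)c3c(OCc5ccccc5)cccc3OCc3ccccc3)cccc2O1 | intermediate
18 | (3R)-1-(2,6-dihydroxyphenyl)-3-{4,5,7-trihydroxy-2-[(2-methyl-4-oxochroman-5-yl)oxy]naphthalen-1-yl}butan-1-one | CC1CC(=O)c2c(Oc3cc(O)c4c(O)cc(O)cc4c3[C@H](C)CC(=O)c3c(O)cccc3O)cccc2O1 | intermediate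
19 | (6R)-4-(2,6-dihydroxyphenyl)-3,9-dihydroxy-6-methyl-7-[(2-methyl-4-oxochroman-5-yl)oxy]-5,6-dihydro-1H-phenalen-1-one | CC1CC(=O)c2c(Oc3cc(O)c4c5c3[C@H](C)CC(c3c(O)cccc3O)=C5C(O)=CC4=O)cccc2O1 | intermediate
20 | (6R)-7-{2-[(E)-but-2-enoyl]-3-hydroxyphenoxy}-4-(2,6-dihydroxyphenyl)-3,9-dihydroxy-6-methyl-5,6-dihydro-1H-phenalen-1-one | C/C=C/C(=O)c1c(O)cccc1Oc1cc(O)c2c3c1[C@H](C)CC(c1c(O)cccc1O)=C3C(O)=CC2=O | intermediate
21 | target: (5R,6R)-4-(2,6-dihydroxyphenyl)-3,9-dihydroxy-6-methyl-5,6-dihydro-1H-phenalen-1-one whose C5 is bridged by (1′S)-CH(CH3)-CH2-C(=O)- to C2″ of a 3″-hydroxyphenyl ring bonded through its C1″ oxygen to C7 (ten-membered ring F) | C[C@H]1CC(=O)c2c(O)cccc2Oc2cc(O)c3c4c2[C@H](C)[C@@H]1C(c1c(O)cccc1O)=C4C(O)=CC3=O | target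

## Step count and least certain steps

Total step count: 13. Longest linear sequence: 10 steps (steps 1, 2, 3, 5, 6, 7, 8, 11, 12, 13).

**Step 13 (key step).** What may go wrong: ring F closure may be slower than intermolecular Michael addition through C2 of a second molecule or than return to the chromanone; attack on the other enone face would give the C1′ epimer; a base-induced hydrogen shift in the transient 1H-phenalene tautomer would erode C6; the polyphenolate may be oxidised by traces of air. The two stages can be run separately if stage 1 needs stronger acid. Fallback (changes the order of ring formation and the nucleophile): it sets out from 17 and returns at 21. Compound 17 is treated with Cs2CO3 in DMSO at high dilution, so that the chromanone opens by E1cB and the enolate of the C4 ketone adds through C5 to the liberated enone, giving the benzyl-protected ten-membered 1,5-diketone F1, in which C5 is still epimerisable to its more stable configuration. Hydrogenolysis (H2, Pd/C) then gives the debenzylated ten-membered diketone F2, and acid (TsOH, MeCN) closes ring C by attack of C3a on the C4 ketone and dehydration to 21.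

**Step 11.** What may go wrong: protonolysis of the C–B bond of the hindered, electron-rich 2-aryloxy-1-naphthyl boronate may outrun transmetalation and insertion, and base may open the chromanone and create a second acceptor. Fallback (the stereocentre is set by hydride delivery, not aryl delivery): it sets out from 10 and 16 and returns at 17. A Mizoroki–Heck reaction of 10 with 16 (Pd(OAc)2, P(t-Bu)3·HBF4, Cy2NMe, dioxane, 100 °C) gives the β-aryl-β-methyl enone (E)-1-[2,6-bis(benzyloxy)phenyl]-3-{4,5,7-tris(benzyloxy)-2-[(2-methyl-4-oxochroman-5-yl)oxy]naphthalen-1-yl}but-2-en-1-one F3. Its C=C bond is then reduced enantioselectively by a copper hydride catalyst (Cu(OAc)2, the DTBM-SEGPHOS antipode that gives the R centre, (EtO)2MeSiH, t-BuOH, toluene, 0 °C) to give 17.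

**Step 5.** What may go wrong: arylation at the peri-hydroxyl or at both hydroxyls, C-arylation of the diketone-like diol, and base-induced opening of 7 at the SNAr temperature. Fallback (the two hydroxyls are differentiated by silylation before any arylation): it sets out from 4 and returns at 10, bypassing steps 5 to 7. Silylation with i-Pr3SiCl and imidazole at the less hindered hydroxyl gives 6,8-bis(benzyloxy)-3-{[tri(propan-2-yl)silyl]oxy}naphthalen-1-ol F4. NBS gives 6,8-bis(benzyloxy)-4-bromo-3-{[tri(propan-2-yl)silyl]oxy}naphthalen-1-ol F5. Benzylation (BnBr, NaH, THF, 0 °C) gives {[4,5,7-tris(benzyloxy)-1-bromonaphthalen-2-yl]oxy}tri(propan-2-yl)silane F6. Fluoride (Bu4NF, THF) gives 4,5,7-tris(benzyloxy)-1-bromonaphthalen-2-ol F7, whose single hydroxyl is arylated with 7 (Cs2CO3, DMSO) to give 10.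

**Step 12.** What may go wrong: incomplete cleavage of the hindered benzyl ethers, over-reduction of a benzylic carbonyl on prolonged exposure, and aerial oxidation of the pentaphenol during filtration. Fallback (Lewis-acid dealkylation merged with ring C closure in place of hydrogenolysis): it sets out from 17 and returns at 19, the first intermediate of step 13. Compound 17 is treated with BCl3 and pentamethylbenzene in CH2Cl2 at −78 °C, which removes the five benzyl groups as their adducts with the scavenger while the Lewis acid effects the peri cyclodehydration; after a methanol quench, stage 2 of step 13 is applied to the crude 19. This fallback makes no new compound (F0).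

## Further compounds

F1 | step 13 | benzyl-protected ten-membered 1,5-diketone (C5–C1′ bond formed, ring C open, ring A phenol free) | C[C@H]1CC(=O)c2c(O)cccc2Oc2cc(OCc3ccccc3)c3c(OCc4ccccc4)cc(OCc4ccccc4)cc3c2[C@H](C)[C@@H]1C(=O)c1c(OCc2ccccc2)cccc1OCc1ccccc1
F2 | step 13 | debenzylated ten-membered 1,5-diketone (hexaphenol; ring C open) | C[C@H]1CC(=O)c2c(O)cccc2Oc2cc(O)c3c(O)cc(O)cc3c2[C@H](C)[C@@H]1C(=O)c1c(O)cccc1O
F3 | step 11 | (E)-1-[2,6-bis(benzyloxy)phenyl]-3-{4,5,7-tris(benzyloxy)-2-[(2-methyl-4-oxochroman-5-yl)oxy]naphthalen-1-yl}but-2-en-1-one | CC1CC(=O)c2c(Oc3cc(OCc5ccccc5)c4c(OCc5ccccc5)cc(OCc5ccccc5)cc4c3/C(C)=C/C(=O)c3c(OCc5ccccc5)cccc3OCc3ccccc3)cccc2O1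
F4 | step 5 | 6,8-bis(benzyloxy)-3-{[tri(propan-2-yl)silyl]oxy}naphthalen-1-ol | CC(C)[Si](Oc1cc(O)c2c(OCc3ccccc3)cc(OCc3ccccc3)cc2c1)(C(C)C)C(C)C
F5 | step 5 | 6,8-bis(benzyloxy)-4-bromo-3-{[tri(propan-2-yl)silyl]oxy}naphthalen-1-ol | CC(C)[Si](Oc1cc(O)c2c(OCc3ccccc3)cc(OCc3ccccc3)cc2c1Br)(C(C)C)C(C)C
F6 | step 5 | {[4,5,7-tris(benzyloxy)-1-bromonaphthalen-2-yl]oxy}tri(propan-2-yl)silane | CC(C)[Si](Oc1cc(OCc3ccccc3)c2c(OCc3ccccc3)cc(OCc3ccccc3)cc2c1Br)(C(C)C)C(C)C
F7 | step 5 | 4,5,7-tris(benzyloxy)-1-bromonaphthalen-2-ol | Oc1cc(OCc3ccccc3)c2c(OCc3ccccc3)cc(OCc3ccccc3)cc2c1Br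
F0 | step 12 | none | none
A1 | alternative 1 | (5R,6R)-4-(2,6-dihydroxyphenyl)-5-[(2S)-4-(2-fluoro-6-methoxyphenyl)-4-oxobutan-2-yl]-3,7,9-trihydroxy-6-methyl-5,6-dihydro-1H-phenalen-1-one | C[C@@H](CC(=O)c1c(OC)cccc1F)[C@H]1C(c2c(O)cccc2O)=C2C(O)=CC(=O)c3c(O)cc(O)c(c23)[C@@H]1C
A2 | alternative 2 | (3S)-3-[(5R,6R)-4-(2,6-dihydroxyphenyl)-3,9-dihydroxy-7-(3-hydroxyphenoxy)-6-methyl-1-oxo-5,6-dihydro-1H-phenalen-5-yl]butanoic acid | C[C@@H](CC(=O)O)[C@H]1C(c2c(O)cccc2O)=C2C(O)=CC(=O)c3c(O)cc(Oc4cccc(O)c4)c(c23)[C@@H]1C
A3 | alternative 3 | (2E,3S)-1-(2,6-dihydroxyphenyl)-2-ethylidene-5-{2-hydroxy-6-[(4,5,7-trihydroxynaphthalen-2-yl)oxy]phenyl}-3-methylpentane-1,5-dione | C/C=C(/C(=O)c1c(O)cccc1O)[C@@H](C)CC(=O)c1c(O)cccc1Oc1cc(O)c2c(O)cc(O)cc2c1
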